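**Retrosynthetic overview**

1. Numbering used: ring C1 (the CH that carries the side chain), C2H2, C3=C4 (C4 bears C18H2OH), C5, C6, C7=C8 (C8 bears CH3), C9, C10, C11=C12 (C12 bears CH3), C13, C14; C15 is the side-chain carbinol carbon.
2. Key disconnection: the C8–C9 bond of the 14-membered carbocycle (the only ring, closed last), made by Ni-electrocatalytic decarboxylative alkenylation within seco compound 22 ((E)-C8 alkenyl iodide plus C9 carboxyl as N-acyloxyphthalimide, CO2 lost). Enabling feature: C8 is the methyl-bearing sp2 carbon of the C7=C8 ring alkene and C9 is its primary, non-allylic CH2 neighbour in the C7=C8/C11=C12 1,5-diene, so a C9 radical has no alkene in 5-exo or 6-exo reach and the E geometry is carried in on the iodide.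
3. The seco chain comes from three pieces: C12–C13 by hydroboration/B-alkyl Suzuki coupling with Z-iodide 16, C2–C3 by Negishi coupling with Z-iodide 12 (from a three-component anti-carbomagnesiation/iodination of propargyl alcohol), and C8–I by hydrozirconation/iodination of a methyl-capped alkyne.
4. Both stereocentres come from nerol: Sharpless epoxidation, then vinyl-cuprate opening at the secondary epoxide carbon with inversion gives the C1/C15 pair together with both ring arms (CH2OH becomes C2, vinyl becomes C14–C13).
5. Ring order: no ring exists before step 14, which closes the 14-membered carbocycle C1–C14; desilylation then gives the target.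

Key step: step 14

Remark (assumptions): nerol, pent-3-yn-1-ol, prop-2-yn-1-ol and methyl 4-oxobutanoate are taken as commercial. The CIP label of the ring CH changes formally in some intermediates (substituent priorities change) while its spatial arrangement is that set in step 2.

**Route**

Step 1
Reactants: 1 nerol
Product: 2 [(2S,3R)-3-methyl-3-(4-methylpent-3-en-1-yl)oxiran-2-yl]methanol
Conditions: Ti(OiPr)4 (cat.), L-(+)-diethyl tartrate (cat.), t-BuOOH, 4 Å MS, CH2Cl2, −20 °C
Reagents that add atoms: tert-butyl hydroperoxide, CC(C)(C)OO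
Why: Sharpless asymmetric epoxidation of the (Z)-allylic alcohol; the L-(+)-tartrate/Ti complex should deliver oxygen to one face of C2=C3 and set both epoxide carbons (2S,3R), leaving the remote trisubstituted alkene untouched.

Step 2
Reactants: 2 [(2S,3R)-3-methyl-3-(4-methylpent-3-en-1-yl)oxiran-2-yl]methanol
Product: 3 (2R,3R)-2-ethenyl-3,7-dimethyloct-6-ene-1,3-diol
Conditions: CH2=CHMgBr (4 equiv), CuI (15 mol%), THF/Et2O, −30 → 0 °C; aq. NH4Cl
Reagents that add atoms: vinylmagnesium bromide, C=C[Mg]Br
Why: Copper-catalysed SN2 opening of a 3,3-disubstituted 2,3-epoxy alcohol; the vinyl cuprate should attack the secondary epoxide carbon with inversion (the tertiary carbon is blocked), which sets the ring CH (C1) and keeps the tertiary carbinol (C15) as fixed in the epoxide.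

Step 3
Reactants: 3 (2R,3R)-2-ethenyl-3,7-dimethyloct-6-ene-1,3-diol
Product: 4 (3S,4R)-3-(iodomethyl)-4,8-dimethylnona-1,7-dien-4-ol
Conditions: PPh3, imidazole, I2 (pre-mixed, PPh3 in slight excess), CH2Cl2, 0 °C → rt
Reagents that add atoms: iodine, II
Why: Appel-type (Garegg–Samuelsson) iodination; only the primary hydroxyl forms the alkoxyphosphonium ion and is displaced by iodide, so the tertiary alcohol and both stereocentres should be untouched.

Step 4
Reactants: 4 (3S,4R)-3-(iodomethyl)-4,8-dimethylnona-1,7-dien-4-ol
Product: 5 triethyl{[(3S,4R)-3-(iodomethyl)-4,8-dimethylnona-1,7-dien-4-yl]oxy}silane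
Conditions: TESOTf, 2,6-lutidine, CH2Cl2, −78 → 0 °C
Reagents that add atoms: triethylsilyl triflate, CC[Si](CC)(CC)OS(=O)(=O)C(F)(F)F
Why: Silylation of the hindered tertiary alcohol with a silyl triflate, so that no acidic OH quenches the organozinc of step 8; no stereocentre is touched.

Step 5
Reactants: 6 pent-3-yn-1-ol
Product: 7 5-bromopent-2-yne
Conditions: CBr4, PPh3, CH2Cl2, 0 °C
Reagents that add atoms: carbon tetrabromide, BrC(Br)(Br)Br
Why: Appel bromination of a primary alcohol (SN2 at the carbinol carbon); the internal alkyne is inert.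

Step 6
Reactants: 7 5-bromopent-2-yne; 8 prop-2-yn-1-ol
Product: 11 (2Z)-2-(iodomethylidene)hept-5-yn-1-ol, via pent-3-yn-1-ylmagnesium bromide 9 (not isolated), via (Z)-alkenylmagnesium alkoxide 10 (not isolated)
Conditions: 7, Mg, THF (gives 9, 2.5 equiv); 8, CuI (10 mol%), THF, −10 °C → rt; then I2, −78 → 0 °C
Reagents that add atoms: iodine, II
Why: Copper-catalysed anti-carbomagnesiation of the propargylic alkoxide joins three components (Grignard reagent, propargyl alcohol, iodine): the alkyl group adds to the carbon next to CH2O and magnesium ends on the terminal carbon cis to CH2O in a five-membered chelate, so iodinolysis with retention should give the Z-iodide that later fixes the C3=C4 geometry.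

Step 7
Reactants: 11 (2Z)-2-(iodomethylidene)hept-5-yn-1-ol
Product: 12 tert-butyl{[(2Z)-2-(iodomethylidene)hept-5-yn-1-yl]oxy}dimethylsilane
Conditions: TBSCl, imidazole, CH2Cl2, 0 °C → rt
Reagents that add atoms: tert-butyldimethylsilyl chloride, CC(C)(C)[Si](C)(C)Cl
Why: Standard silylation of the primary allylic alcohol; the alkene geometry is not affected.

Step 8
Reactants: 5 triethyl{[(3S,4R)-3-(iodomethyl)-4,8-dimethylnona-1,7-dien-4-yl]oxy}silane; 12 tert-butyl{[(2Z)-2-(iodomethylidene)hept-5-yn-1-yl]oxy}dimethylsilane
Product: 14 tert-butyl{[(2Z,5S,6R)-5-ethenyl-6,10-dimethyl-2-(pent-3-yn-1-yl)-6-(triethylsilyloxy)undeca-2,9-dien-1-yl]oxy}dimethylsilane, via alkylzinc iodide 13 (not isolated)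
Conditions: 5, Zn dust (TMSCl/BrCH2CH2Br-activated), LiCl, THF, 40 °C; then 12, Pd(OAc)2 (3 mol%), SPhos (6 mol%), THF, rt → 40 °C
Reagents that add atoms: none
Why: Negishi C(sp3)–C(sp2) coupling; zinc insertion into the primary C–I bond and Pd-catalysed coupling with the alkenyl iodide with retention should form C2–C3 and the 3Z alkene (C2 cis to CH2OTBS) without touching the stereocentres.

Step 9
Reactants: 15 methyl 4-oxobutanoate
Product: 16 methyl (4Z)-5-iodohex-4-enoate
Conditions: EtPPh3I, n-BuLi, THF, rt; I2, −78 °C; NaHMDS, −20 °C; then 15, −78 °C → rt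
Reagents that add atoms: ethyltriphenylphosphonium iodide, CC[P+](c1ccccc1)(c1ccccc1)c1ccccc1.[I-]; iodine, II
Why: Stork–Zhao-type Wittig olefination with the α-iodo ylide, which under kinetic conditions should give the (Z)-2-iodoalk-2-ene (chain cis to iodine); the ester is not attacked at low temperature.

Step 10
Reactants: 14 tert-butyl{[(2Z,5S,6R)-5-ethenyl-6,10-dimethyl-2-(pent-3-yn-1-yl)-6-(triethylsilyloxy)undeca-2,9-dien-1-yl]oxy}dimethylsilane; 16 methyl (4Z)-5-iodohex-4-enoate
Product: 18 seco methyl ester (14 with CH=CH2 replaced by CH2CH2–C(CH3)=CH–CH2CH2CO2CH3 of Z geometry), via B-alkyl-9-BBN adduct 17 (not isolated)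
Conditions: 9-BBN (1.3 equiv), THF, 0 °C → rt; then 16, PdCl2(dppf) (8 mol%), AsPh3, Cs2CO3, DMF/H2O, rt
Reagents that add atoms: none
Why: Anti-Markovnikov hydroboration of the only monosubstituted alkene, then B-alkyl Suzuki–Miyaura coupling with retention of the iodide geometry, should form C12–C13 and the 11Z alkene; trisubstituted alkenes and the internal alkyne react far more slowly with 9-BBN and no stereocentre is formed.

Step 11
Reactants: 18 seco methyl ester
Product: 20 (E)-alkenyl iodide ester (18 with CH2–C≡C–CH3 converted to CH2–CH=C(I)–CH3), via alkenylzirconocene chloride 19 (not isolated)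
Conditions: Cp2Zr(H)Cl (2.2 equiv), THF, rt → 40 °C; then I2, 0 °C; aq. Na2S2O3/NaHCO3
Reagents that add atoms: iodine, II
Why: Syn-hydrozirconation (Schwartz reagent) of the methyl-capped alkyne, with zirconium settling on the carbon next to CH3 after equilibration, and iodinolysis with retention should give the (E)-2-iodoalk-2-ene (C6 trans to iodine) that carries the 7E geometry.

Step 12
Reactants: 20 (E)-alkenyl iodide ester
Product: 21 seco carboxylic acid (CO2H in place of CO2CH3 of 20)
Conditions: LiOH·H2O, THF/MeOH/H2O, rt; then cold 0.5 M HCl to pH 4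
Reagents that add atoms: lithium hydroxide, [Li+].[OH-]
Why: Saponification of the methyl ester (acyl substitution by hydroxide); silyl ethers, alkenyl iodide and stereocentres should be stable to these conditions.

Step 13
Reactants: 21 seco carboxylic acid
Product: 22 N-acyloxyphthalimide (redox-active) ester of 21
Conditions: N-hydroxyphthalimide, DIC, DMAP (cat.), CH2Cl2, rt
Reagents that add atoms: N-hydroxyphthalimide, O=C1c2ccccc2C(=O)N1O
Why: Carbodiimide-mediated esterification; it arms C9 for single-electron decarboxylation and touches nothing else.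

Step 14
Reactants: 22 N-acyloxyphthalimide ester of 21
Product: 23 bis-silyl ether of the target (C18–OTBS, C15–OTES; 3Z,7E,11Z macrocycle)
Conditions: NiCl2·6H2O (30 mol%), 2,2'-bipyridine (30 mol%), AgNO3 (0.5 equiv), LiCl, DMF, Mg anode(+)/RVC cathode(−), undivided cell, constant current, rt; 22 added by syringe pump (≤2 mM)
Reagents that add atoms: none
Why: Proposed new method: cathodically generated low-valent (bpy)Ni oxidatively adds the C8–I bond, while single-electron reduction of the N-acyloxyphthalimide (by low-valent Ni or at the silver-coated cathode) releases CO2, phthalimide anion and the primary C9 radical; capture of this radical by the alkenyl–Ni(II) centre of the same molecule and reductive elimination from Ni(III) form C8–C9, the Mg anode supplying the electrons. The closest known reaction type is the intermolecular Ni-electrocatalytic decarboxylative alkenylation of redox-active esters with alkenyl iodides used to assemble 1,5-polyenes; what is new is its use as an end-to-end macrocyclization. The 14-membered ring closes by intramolecular C(sp2)–C(sp3) cross-electrophile coupling (radical–nickel recombination, then reductive elimination), not by radical addition to an alkene. No stereocentre is formed: C1 and C15 are remote and untouched, and the 7E geometry is carried over from the (E)-alkenyl iodide because oxidative addition and reductive elimination at the alkenyl carbon proceed with retention. The step needs ring closure to win over oligomerization and over reduction of the radical, which slow addition of 22 and a high Ni loading should secure, and it needs a radical that does nothing else: C9 is primary, not allylic, and the only alkene within reach (C11=C12) is homoallylic, so there is no 5-exo or 6-exo pathway and only a reversible 3-exo closure.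

Step 15
Reactants: 23 bis-silyl ether of the target
Product: 24 (2R)-2-[(1R,3Z,7E,11Z)-4-(hydroxymethyl)-8,12-dimethylcyclotetradeca-3,7,11-trien-1-yl]-6-methylhept-5-en-2-ol (CNP0389814.1)
Conditions: TBAF (5 equiv), THF, rt → 45 °C
Reagents that add atoms: none
Why: Fluoride-mediated desilylation should remove the primary TBS and the tertiary TES ether in one operation without affecting alkenes or stereocentres.

**Compound list**

1 | nerol, (2Z)-3,7-dimethylocta-2,6-dien-1-ol | CC(C)=CCC/C(C)=C\CO | starting material
2 | [(2S,3R)-3-methyl-3-(4-methylpent-3-en-1-yl)oxiran-2-yl]methanol | CC(C)=CCC[C@@]1(C)O[C@H]1CO | intermediate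
3 | (2R,3R)-2-ethenyl-3,7-dimethyloct-6-ene-1,3-diol | CC(C)=CCC[C@@](C)(O)[C@H](C=C)CO | intermediate
4 | (3S,4R)-3-(iodomethyl)-4,8-dimethylnona-1,7-dien-4-ol | CC(C)=CCC[C@@](C)(O)[C@H](C=C)CI | intermediate
5 | triethyl{[(3S,4R)-3-(iodomethyl)-4,8-dimethylnona-1,7-dien-4-yl]oxy}silane | CC(C)=CCC[C@@](C)(O[Si](CC)(CC)CC)[C@H](C=C)CI | intermediate
6 | pent-3-yn-1-ol | CC#CCCO | starting material
7 | 5-bromopent-2-yne | CC#CCCBr | intermediate
8 | prop-2-yn-1-ol | C#CCO | starting material
9 | pent-3-yn-1-ylmagnesium bromide | CC#CCC[Mg]Br | intermediate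
10 | (Z)-alkenylmagnesium alkoxide (Mg on the terminal alkene carbon, cis to CH2OMgBr) | Br[Mg]/C=C(\CO[Mg]Br)CCC#CC | intermediate
11 | (2Z)-2-(iodomethylidene)hept-5-yn-1-ol | OC/C(=C\I)CCC#CC | intermediate
12 | tert-butyl{[(2Z)-2-(iodomethylidene)hept-5-yn-1-yl]oxy}dimethylsilane | CC(C)(C)[Si](C)(C)OC/C(=C\I)CCC#CC | intermediate
13 | alkylzinc iodide (5 with CH2I converted to CH2ZnI) | CC(C)=CCC[C@@](C)(O[Si](CC)(CC)CC)[C@H](C=C)C[Zn]I | intermediate
14 | tert-butyl{[(2Z,5S,6R)-5-ethenyl-6,10-dimethyl-2-(pent-3-yn-1-yl)-6-(triethylsilyloxy)undeca-2,9-dien-1-yl]oxy}dimethylsilane | CC(C)=CCC[C@@](C)(O[Si](CC)(CC)CC)[C@H](C=C)C/C=C(\CO[Si](C)(C)C(C)(C)C)CCC#CC | intermediate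
15 | methyl 4-oxobutanoate | COC(=O)CCC=O | starting material
16 | methyl (4Z)-5-iodohex-4-enoate | COC(=O)CC/C=C(/C)I | intermediate
17 | B-alkyl-9-BBN adduct (14 with CH=CH2 converted to CH2CH2–9-BBN) | CC(C)=CCC[C@@](C)(O[Si](CC)(CC)CC)[C@H](CCB1C2CCCC1CCC2)C/C=C(\CO[Si](C)(C)C(C)(C)C)CCC#CC | intermediate
18 | seco methyl ester (14 with CH=CH2 replaced by CH2CH2–C(CH3)=CH–CH2CH2CO2CH3, Z) | CC(C)=CCC[C@@](C)(O[Si](CC)(CC)CC)[C@H](CC/C(C)=C\CCC(=O)OC)C/C=C(\CO[Si](C)(C)C(C)(C)C)CCC#CC | intermediate
19 | alkenylzirconocene chloride (18 with C≡C converted to CH=C(ZrCp2Cl)CH3) | CC(C)=CCC[C@@](C)(O[Si](CC)(CC)CC)[C@H](CC/C(C)=C\CCC(=O)OC)C/C=C(\CO[Si](C)(C)C(C)(C)C)CC/C=C(\C)[Zr](Cl)(C1C=CC=C1)C1C=CC=C1 | intermediate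
20 | (E)-alkenyl iodide ester (18 with CH2–C≡C–CH3 converted to CH2–CH=C(I)–CH3) | CC(C)=CCC[C@@](C)(O[Si](CC)(CC)CC)[C@H](CC/C(C)=C\CCC(=O)OC)C/C=C(\CO[Si](C)(C)C(C)(C)C)CC/C=C(\C)I | intermediate
21 | seco carboxylic acid (acid of 20) | CC(C)=CCC[C@@](C)(O[Si](CC)(CC)CC)[C@H](CC/C(C)=C\CCC(=O)O)C/C=C(\CO[Si](C)(C)C(C)(C)C)CC/C=C(\C)I | intermediate
22 | N-acyloxyphthalimide ester of 21 | CC(C)=CCC[C@@](C)(O[Si](CC)(CC)CC)[C@H](CC/C(C)=C\CCC(=O)ON1C(=O)c2ccccc2C1=O)C/C=C(\CO[Si](C)(C)C(C)(C)C)CC/C=C(\C)I | intermediate
23 | bis-silyl ether of the target (C18–OTBS, C15–OTES) | CC(C)=CCC[C@@](C)(O[Si](CC)(CC)CC)[C@H]1C/C=C(\CO[Si](C)(C)C(C)(C)C)CC/C=C(\C)CC/C=C(/C)CC1 | intermediate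
24 | (2R)-2-[(1R,3Z,7E,11Z)-4-(hydroxymethyl)-8,12-dimethylcyclotetradeca-3,7,11-trien-1-yl]-6-methylhept-5-en-2-ol | CC(C)=CCC[C@@](C)(O)[C@H]1C/C=C(\CO)CC/C=C(\C)CC/C=C(/C)CC1 | target

**Step count and risks**

Total steps: 15. Longest linear sequence: 11 (steps 1–4, 8, 10–15 from nerol). Side branches: steps 5–7 (to 12) and step 9 (to 16).

Steps most likely to fail:

1. Step 14 (Proposed new method). The risks are oligomerization by intermolecular radical capture, hydrogen-atom abstraction or over-reduction of the C9 radical before it reaches nickel (giving the linear decarboxylated chain), and partial Z→E erosion at C11=C12 through reversible cyclopropylcarbinyl closure of the homoallylic radical. Fallback with known chemistry, setting out from 22 and returning at 23: photochemical decarboxylative borylation of 22 (bis(catecholato)diboron, DMAc, blue LEDs, rt; then pinacol, Et3N), in which the radical is trapped intermolecularly by the diboron at high concentration, should give the seco alkenyl iodide pinacol boronate F1. An intramolecular B-alkyl Suzuki–Miyaura macrocyclization of F1 (Pd(OAc)2/SPhos, aq. K3PO4, THF, 70 °C, slow addition) should then form C8–C9 with retention of the E-iodide geometry and deliver 23.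

2. Step 11. The risks are incomplete regiocontrol of Zr–H addition across the methyl-capped alkyne and competing attack of the excess zirconium hydride on the methyl ester. Fallback, setting out from 18 and returning at 21: the ester is taken out of the hydrometalation by a redox detour. Reduction of 18 with LiBH4 (THF, 0 °C → rt) should give the primary alcohol F2. Hydrozirconation of F2 with a larger excess of Cp2Zr(H)Cl (one equivalent is consumed by the hydroxyl, the rest allows full equilibration), followed by iodinolysis, should give the (E)-alkenyl iodide alcohol F3. Oxidation of F3 with TEMPO/PhI(OAc)2 in MeCN/aqueous buffer should lead directly to acid 21, so that 20 and step 12 are bypassed.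

3. Step 8. The risks are sluggish zinc insertion into the β-branched iodide, protodezincation, and β-hydride elimination at palladium during coupling of the hindered alkylzinc. Fallback, setting out from 5 and returning at 14: iodine–lithium exchange on 5 (t-BuLi, Et2O, −78 °C) and trapping with B-methoxy-9-BBN should give the lithium borinate F4. F4 should couple with 12 in a B-alkyl Suzuki–Miyaura reaction (PdCl2(dppf), K3PO4, DMF, rt) to give 14; 9-BBN attacks neither the vinyl group nor the silyl ether under these conditions because the boron is introduced as the methoxyborane.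

**Further compounds**

F1 | step 14 | seco alkenyl iodide pinacol boronate (C9–Bpin in place of the C9 carboxyl of 22) | CC(C)=CCC[C@@](C)(O[Si](CC)(CC)CC)[C@H](CC/C(C)=C\CCB1OC(C)(C)C(C)(C)O1)C/C=C(\CO[Si](C)(C)C(C)(C)C)CC/C=C(\C)I
F2 | step 11 | primary alcohol from reduction of ester 18 | CC(C)=CCC[C@@](C)(O[Si](CC)(CC)CC)[C@H](CC/C(C)=C\CCCO)C/C=C(\CO[Si](C)(C)C(C)(C)C)CCC#CC
F3 | step 11 | (E)-alkenyl iodide alcohol | CC(C)=CCC[C@@](C)(O[Si](CC)(CC)CC)[C@H](CC/C(C)=C\CCCO)C/C=C(\CO[Si](C)(C)C(C)(C)C)CC/C=C(\C)I
F4 | step 8 | lithium B-alkyl-B-methoxy-9-BBN borinate from 5 | [Li+].CC(C)=CCC[C@@](C)(O[Si](CC)(CC)CC)[C@H](C=C)C[B-]1(OC)C2CCCC1CCC2
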